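The runs come from a simulation with made-up constants, and the scatter is random.

South and south-east each get a small charge of catalyst, 2.5 mol%, less than beta or theta got, and their temperatures lie outside those of both runs.

the same everywhere: substrate 43 mM
- beta: coupling partner 1.5 equiv; catalyst 3.5 mol%; temperature −10 °C; run made earlier
- theta: coupling partner 1.5 equiv; catalyst 5.5 mol%; temperature 1 °C; run made earlier
- south: coupling partner 1.50 equiv; catalyst 2.5 mol%; temperature 5 °C; time 8.0 h
- south-east: coupling partner 1.50 equiv; catalyst 2.5 mol%; temperature −15 °C; time 8.0 h

- beta (time / h: intermediate / %, target / %): 0.833: 5.6, 0.8; 1.33: 7.7, 3.8; 3.00: 16.2, 7.9; 5.00: 21.4, 12.0; 10.0: 33.3, 19.7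
- theta (time / h: intermediate / %, target / %): 0.417: 9.5, 2.8; 0.667: 15.0, 5.1; 1.33: 27.2, 7.2; 2.50: 43.0, 13.5; 5.00: 62.5, 20.6

(standard deviation of a reading: 1 percentage point)



- which one finishes higher in amount of intermediate, in percent of the substrate charged ("neither" within 2 percentage points) (south / south-east / neither)
- amount of intermediate at the end, in percent of the substrate charged, south
- amount of intermediate at the end, in percent of the substrate charged, south-east

Substrate that has gone stands as intermediate plus target, so I read 47.0% left in beta at 10.0 h and 16.9% left in theta at 5.00 h. As pseudo-first-order decay these give 0.0755 /h and 0.356 /h. But is the decay first order? Earlier readings give 0.0813 /h in beta and 0.333 /h in theta; these drift in opposite directions, so I keep the form.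

Scaled in proportion to catalyst, the constants become 0.0539 /h and 0.162 /h. That proportion remains my real doubt: catalyst and temperature changed together in these runs. I commit to it anyway. Drawing the logarithm of the constant straight against temperature gives 0.241 /h for south and 0.0327 /h for south-east. The time in which substrate halves is then 2.88 h in south and 21.2 h in south-east: this is the substrate half-life. After 8.0 h, south has converted 85.4% and south-east 23.0%.

Target per intermediate ends at 0.592 in beta and 0.330 in theta. The same line gives 0.266 for south and 0.772 for south-east, hence intermediate 67.5% and 13.0%. But making target uses coupling partner, and the ratio may follow what remains. So I put these answers back: partner left is 88.0% in south against 86.3% in theta, and 93.3% in south-east against 86.9% in beta. The second round gives 67.2% and 12.6%, a shift of 0.30 percentage points and 0.40 points, so I stop. One objection stays: beta's ratio was still 0.488 at 3.00 h, so target may lag in cold south-east, leaving more intermediate there than I reckon.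

The forecast names south, with 65% (48% to 73%) in south and 14% (7% to 20%) in south-east, holding that “the substrate appears to split in parallel”.

South ends with 65.4% intermediate and south-east with 14.7%, so south finishes higher.

    substrate + catalyst → catalyst + intermediate (k = 3.30 /M/min, Ea = 55.0 kJ/mol)
    coupling partner + catalyst + intermediate ⇌ catalyst + target (K = 4.40 /M, k = 280 /M²/min, Ea = 45.0 kJ/mol, ΔH = −38.0 kJ/mol)
    (constants at 5 °C)

In south-east, my half-life 21.2 h is far longer than the 1.33 h relaxation half-life of the step from intermediate to target, and that relaxation is short against 8.0 h. At 8.00 h substrate still stands at 76.4% in south-east, and intermediate is being made 2.02 times faster than it is used up, each step taken net.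

Take a flask like south-east kept at 10 °C: the same line gives a half-life of 1.75 h, a ratio of 0.204 and so 79.6% intermediate. Computed, that flask holds 77.7% intermediate, with 7.49% substrate left.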